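**Retrosynthetic overview**
- The target comes from desilylation of its side-chain silyl ether; the ten-membered carbocycle is closed last by ring-closing metathesis that forms the cis C1=C10 olefin.
- The oxirane and the α-methylene-γ-lactone come from hydroxyl-directed (threo) epoxidation and lactonisation of an acyclic anti hydroxy ester.
- The C6–C7 bond comes from a chair allylboration of (E)-3-methylhepta-2,6-dienal with a 2-(ethoxycarbonyl)allylboronate that carries C8; C8 steers C7 and the chair fixes C6.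
- The allylboronate comes from bromo-olefination and Negishi coupling of an α-acyloxy aldehyde, itself made by amine-catalysed asymmetric α-acyloxylation of 4-methylpent-4-enal with the side-chain diacyl peroxide (first stereocentre, side chain installed).
- Ring order: oxirane, then lactone, then carbocycle.

Assumption: 4-methylpent-4-enal and ethyl bromo[bis(2,2,2-trifluoroethoxy)phosphoryl]acetate are taken as purchasable; positions are given in germacrane numbering (C1–C15). Tig* = (2E)-4-[(tert-butyldimethylsilyl)oxy]-2-methylbut-2-enoyl.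

**Step 1**
Reactants: 1 (tert-butyldimethylsilyloxy)acetaldehyde; 2 ethyl 2-(triphenylphosphoranylidene)propanoate
Product: 3 ethyl (2E)-4-[(tert-butyldimethylsilyl)oxy]-2-methylbut-2-enoate
Conditions: CH2Cl2, 23 °C, 12 h
Reagents that add atoms: none
Why: Wittig olefination with a stabilised ylide, which places the ester trans to the CH2O arm (E ≥ 95:5).

**Step 2**
Reactants: 3 ethyl (2E)-4-[(tert-butyldimethylsilyl)oxy]-2-methylbut-2-enoate
Product: 4 (2E)-4-[(tert-butyldimethylsilyl)oxy]-2-methylbut-2-enoic acid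
Conditions: LiOH·H2O, THF/MeOH/H2O, 23 °C; then 1 M HCl to pH 4, 0 °C
Reagents that add atoms: lithium hydroxide, [Li+].[OH-]
Why: Ester saponification; the primary silyl ether tolerates mild hydroxide and a brief pH 4 work-up.

**Step 3**
Reactants: 4 (2E)-4-[(tert-butyldimethylsilyl)oxy]-2-methylbut-2-enoic acid (2 equiv)
Product: 5 bis[(2E)-4-[(tert-butyldimethylsilyl)oxy]-2-methylbut-2-enoyl] peroxide
Conditions: DCC (2 equiv), H2O2 (50% aq., 1 equiv), CH2Cl2, −10 → 0 °C
Reagents that add atoms: hydrogen peroxide, OO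
Why: Carbodiimide-mediated double O-acylation of hydrogen peroxide through the O-acylisourea, the standard mild preparation of diacyl peroxides.

**Step 4**
Reactants: 6 4-methylpent-4-enal; 5 bis(Tig*) peroxide
Product: 7 (2R)-4-methyl-1-oxopent-4-en-2-yl (2E)-4-[(tert-butyldimethylsilyl)oxy]-2-methylbut-2-enoate
Conditions: (R)-2-[diphenyl(trimethylsilyloxy)methyl]pyrrolidine (10 mol%), hydroquinone (10 mol%), THF, 0 °C, 6 h; used at once
Reagents that add atoms: none
Why: Proposed new method: enamine-catalysed asymmetric α-acyloxylation with a functionalised alkenoyl peroxide, in which the E-enamine of 6 attacks one peroxide oxygen of 5 (SN2 at oxygen, carboxylate 4 leaving) on its Re face, the face not shielded by the diphenyl(silyloxy)methyl group of the (R)-catalyst, and hydrolysis of the α-acyloxy iminium ion gives 7 with C8 as R, so one step sets the first stereocentre and installs the whole side-chain ester; the closest known reaction is the secondary-amine-catalysed α-benzoyloxylation of aldehydes with dibenzoyl peroxide, the conjugated enoyl peroxide being electronically similar to the aroyl one.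

**Step 5**
Reactants: 7 (2R)-4-methyl-1-oxopent-4-en-2-yl Tig* ester; 8 ethyl bromo[bis(2,2,2-trifluoroethoxy)phosphoryl]acetate
Product: 9 ethyl (2E,4R)-2-bromo-4-{[(2E)-4-[(tert-butyldimethylsilyl)oxy]-2-methylbut-2-enoyl]oxy}-6-methylhepta-2,6-dienoate
Conditions: 8, KOt-Bu, 18-crown-6, THF, −78 °C; then 7, −78 °C, 1 h
Reagents that add atoms: none
Why: Horner–Wadsworth–Emmons olefination of the Still–Gennari type, whose kinetically controlled collapse puts the ester cis to the C8 arm and bromine trans (E by CIP because Br outranks CO2Et); the low temperature protects the α-acyloxy stereocentre.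

**Step 6**
Reactants: 9 ethyl (2E,4R)-2-bromo-4-(Tig*-oxy)-6-methylhepta-2,6-dienoate; 10 2-(iodomethyl)-4,4,5,5-tetramethyl-1,3,2-dioxaborolane
Product: 12 ethyl (2Z,4R)-4-{[(2E)-4-[(tert-butyldimethylsilyl)oxy]-2-methylbut-2-enoyl]oxy}-6-methyl-2-[(4,4,5,5-tetramethyl-1,3,2-dioxaborolan-2-yl)methyl]hepta-2,6-dienoate, via (pinacolboryl)methylzinc iodide 11 (not isolated)
Conditions: 10, Zn (activated with 1,2-dibromoethane and Me3SiCl), THF, 23 °C; then 9, Pd(PPh3)4 (5 mol%), THF, 23 °C
Reagents that add atoms: zinc, [Zn] (ends in intermediate 11, not in 12)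
Why: Negishi cross-coupling with retention of olefin geometry, in which oxidative addition of zerovalent palladium into the C–Br bond of the bromoacrylate outruns ionisation of the allylic ester; it gives the allylboronate with the C8 arm trans to CH2B.

**Step 7**
Reactants: 13 hex-5-en-2-one; 14 diethyl {2-[methoxy(methyl)amino]-2-oxoethyl}phosphonate
Product: 15 (2E)-N-methoxy-N,3-dimethylhepta-2,6-dienamide
Conditions: NaH, THF, 0 °C → reflux; E isomer separated by chromatography (E:Z about 4:1)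
Reagents that add atoms: none
Why: Horner–Wadsworth–Emmons olefination of a methyl ketone, which places the amide trans to the longer chain in the major isomer.

**Step 8**
Reactants: 15 (2E)-N-methoxy-N,3-dimethylhepta-2,6-dienamide
Product: 16 (2E)-3-methylhepta-2,6-dienal
Conditions: i-Bu2AlH, THF, −78 °C; aq. potassium sodium tartrate
Reagents that add atoms: none
Why: Weinreb amide reduction, which stops at the aldehyde through the chelated tetrahedral intermediate and keeps the E geometry.

**Step 9**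
Reactants: 12 allylboronate; 16 (2E)-3-methylhepta-2,6-dienal
Product: 17 ethyl (3S,4R,5E)-3-[(1R)-1-{[(2E)-4-[(tert-butyldimethylsilyl)oxy]-2-methylbut-2-enoyl]oxy}-3-methylbut-3-en-1-yl]-4-hydroxy-6-methyl-2-methylidenedeca-5,9-dienoate
Conditions: Sc(OTf)3 (10 mol%), toluene, −78 → −20 °C; aq. NaHCO3
Reagents that add atoms: none
Why: Lewis-acid-accelerated allylboration through a closed chair, in which the aldehyde substituent and the C8 arm (trans to CH2B) are both equatorial and so give the anti C6/C7 pair (later the trans-lactone), while H8 eclipses the olefin to avoid allylic 1,3-strain with the cis ester, the C8–C9 bond lies anti to the forming bond and the smaller acyloxy oxygen sits on the attacked face, which sets C7 and with it C6 from C8; the low temperature leaves the hydroxy ester unlactonised.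

**Step 10**
Reactants: 17 anti hydroxy ester
Product: 19 (1R)-1-[(2S,3R)-2-[(2R,3R)-3-(but-3-en-1-yl)-3-methyloxiran-2-yl]-4-methylidene-5-oxooxolan-3-yl]-3-methylbut-3-en-1-yl (2E)-4-[(tert-butyldimethylsilyl)oxy]-2-methylbut-2-enoate, via epoxy hydroxy ester 18 (not isolated)
Conditions: VO(acac)2 (5 mol%), t-BuOOH, CH2Cl2, 0 °C; then PPTS (20 mol%), 23 °C
Reagents that add atoms: tert-butyl hydroperoxide, CC(C)(C)OO
Why: Hydroxyl-directed epoxidation, chemoselective for the allylic alcohol olefin, in which allylic 1,3-strain between the C4 methyl (cis to C6) and the carbinol substituents holds H6 in the olefin plane so that oxygen is delivered syn to the hydroxyl and gives the threo (4R,5R) epoxy alcohol; mild acid then closes the γ-lactone by transesterification.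

**Step 11**
Reactants: 19 epoxy lactone diene
Product: 20 (1(10)Z,4R,5R,6S,7R,8R)-8-{[(2E)-4-[(tert-butyldimethylsilyl)oxy]-2-methylbut-2-enoyl]oxy}-4,5-epoxygermacra-1(10),11(13)-dien-12,6-olide
Conditions: second-generation Hoveyda–Grubbs catalyst (10 mol%), 1,4-benzoquinone (20 mol%), toluene (1 mM), 80 °C
Reagents that add atoms: none
Why: Ring-closing metathesis, in which the catalyst loads at the vinyl group and closes onto the 1,1-disubstituted olefin of the arm on the neighbouring lactone carbon; the ten-membered ring favours the less strained cis ring olefin (C2 cis to C9), and the electron-poor α-methylene lactone and enoate stay out.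

**Step 12**
Reactants: 20 silyl-protected macrocycle
Product: 21 (1(10)Z,4R,5R,6S,7R,8R)-4,5-epoxy-8-{[(2E)-4-hydroxy-2-methylbut-2-enoyl]oxy}germacra-1(10),11(13)-dien-12,6-olide (target CNP0198076.5)
Conditions: Bu4NF/AcOH (1:1), THF, 0 → 23 °C
Reagents that add atoms: none
Why: Acetic-acid-buffered fluoride desilylation of the primary allylic silyl ether, mild enough for the α-methylene lactone, the oxirane and the C8 ester.

**Compound list**
1 | (tert-butyldimethylsilyloxy)acetaldehyde | O=CCO[Si](C)(C)C(C)(C)C | starting material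
2 | ethyl 2-(triphenylphosphoranylidene)propanoate | CCOC(=O)C(C)=P(c1ccccc1)(c1ccccc1)c1ccccc1 | starting material
3 | ethyl (2E)-4-[(tert-butyldimethylsilyl)oxy]-2-methylbut-2-enoate | CCOC(=O)/C(C)=C/CO[Si](C)(C)C(C)(C)C | intermediate
4 | (2E)-4-[(tert-butyldimethylsilyl)oxy]-2-methylbut-2-enoic acid | O=C(O)/C(C)=C/CO[Si](C)(C)C(C)(C)C | intermediate
5 | bis[(2E)-4-[(tert-butyldimethylsilyl)oxy]-2-methylbut-2-enoyl] peroxide | CC(C)(C)[Si](C)(C)OC/C=C(\C)C(=O)OOC(=O)/C(C)=C/CO[Si](C)(C)C(C)(C)C | intermediate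
6 | 4-methylpent-4-enal | C=C(C)CCC=O | starting material
7 | (2R)-4-methyl-1-oxopent-4-en-2-yl (2E)-4-[(tert-butyldimethylsilyl)oxy]-2-methylbut-2-enoate | O=C[C@H](OC(=O)/C(C)=C/CO[Si](C)(C)C(C)(C)C)CC(C)=C | intermediate
8 | ethyl bromo[bis(2,2,2-trifluoroethoxy)phosphoryl]acetate | CCOC(=O)C(Br)P(=O)(OCC(F)(F)F)OCC(F)(F)F | starting material
9 | ethyl (2E,4R)-2-bromo-4-{[(2E)-4-[(tert-butyldimethylsilyl)oxy]-2-methylbut-2-enoyl]oxy}-6-methylhepta-2,6-dienoate | CCOC(=O)/C(Br)=C\[C@H](OC(=O)/C(C)=C/CO[Si](C)(C)C(C)(C)C)CC(C)=C | intermediate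
10 | 2-(iodomethyl)-4,4,5,5-tetramethyl-1,3,2-dioxaborolane | ICB1OC(C)(C)C(C)(C)O1 | starting material
11 | (pinacolboryl)methylzinc iodide | I[Zn]CB1OC(C)(C)C(C)(C)O1 | intermediate
12 | ethyl (2Z,4R)-4-{[(2E)-4-[(tert-butyldimethylsilyl)oxy]-2-methylbut-2-enoyl]oxy}-6-methyl-2-[(4,4,5,5-tetramethyl-1,3,2-dioxaborolan-2-yl)methyl]hepta-2,6-dienoate | CCOC(=O)/C(CB1OC(C)(C)C(C)(C)O1)=C\[C@H](OC(=O)/C(C)=C/CO[Si](C)(C)C(C)(C)C)CC(C)=C | intermediate
13 | hex-5-en-2-one | CC(=O)CCC=C | starting material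
14 | diethyl {2-[methoxy(methyl)amino]-2-oxoethyl}phosphonate | CCOP(=O)(OCC)CC(=O)N(C)OC | starting material
15 | (2E)-N-methoxy-N,3-dimethylhepta-2,6-dienamide | C=CCC/C(C)=C/C(=O)N(C)OC | intermediate
16 | (2E)-3-methylhepta-2,6-dienal | C=CCC/C(C)=C/C=O | intermediate
17 | ethyl (3S,4R,5E)-3-[(1R)-1-{[(2E)-4-[(tert-butyldimethylsilyl)oxy]-2-methylbut-2-enoyl]oxy}-3-methylbut-3-en-1-yl]-4-hydroxy-6-methyl-2-methylidenedeca-5,9-dienoate | CCOC(=O)C(=C)[C@@H]([C@H](O)/C=C(\C)CCC=C)[C@H](OC(=O)/C(C)=C/CO[Si](C)(C)C(C)(C)C)CC(C)=C | intermediate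
18 | ethyl (3S,4S)-4-[(2R,3R)-3-(but-3-en-1-yl)-3-methyloxiran-2-yl]-3-[(1R)-1-{[(2E)-4-[(tert-butyldimethylsilyl)oxy]-2-methylbut-2-enoyl]oxy}-3-methylbut-3-en-1-yl]-4-hydroxy-2-methylidenebutanoate | CCOC(=O)C(=C)[C@@H]([C@H](O)[C@H]3O[C@]3(C)CCC=C)[C@H](OC(=O)/C(C)=C/CO[Si](C)(C)C(C)(C)C)CC(C)=C | intermediate
19 | (1R)-1-[(2S,3R)-2-[(2R,3R)-3-(but-3-en-1-yl)-3-methyloxiran-2-yl]-4-methylidene-5-oxooxolan-3-yl]-3-methylbut-3-en-1-yl (2E)-4-[(tert-butyldimethylsilyl)oxy]-2-methylbut-2-enoate | C=C1C(=O)O[C@H]([C@H]3O[C@]3(C)CCC=C)[C@H]1[C@H](OC(=O)/C(C)=C/CO[Si](C)(C)C(C)(C)C)CC(C)=C | intermediate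
20 | (1(10)Z,4R,5R,6S,7R,8R)-8-{[(2E)-4-[(tert-butyldimethylsilyl)oxy]-2-methylbut-2-enoyl]oxy}-4,5-epoxygermacra-1(10),11(13)-dien-12,6-olide | C=C1C(=O)O[C@H]2[C@H]1[C@H](OC(=O)/C(C)=C/CO[Si](C)(C)C(C)(C)C)C/C(C)=C\CC[C@@]1(C)O[C@H]21 | intermediate
21 | (1(10)Z,4R,5R,6S,7R,8R)-4,5-epoxy-8-{[(2E)-4-hydroxy-2-methylbut-2-enoyl]oxy}germacra-1(10),11(13)-dien-12,6-olide | C=C1C(=O)O[C@H]2[C@H]1[C@H](OC(=O)/C(C)=C/CO)C/C(C)=C\CC[C@@]1(C)O[C@H]21 | target

**Step count**
Total: 12 steps. Longest linear sequence: 10 steps (steps 1–6, then 9–12).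

**Steps most likely to fail**

Step 4 (the proposed new α-acyloxylation) may fail through low turnover or N-acyloxylation of the catalyst. The fallback uses known chemistry, sets out from 6 and acid 4, and returns at 7. Aldehyde 6 is α-aminoxylated with nitrosobenzene under L-proline catalysis (Re-face delivery through the carboxylic acid hydrogen bond, same R sense) and reduced in the same flask with NaBH4 to (2R)-4-methyl-2-[(phenylamino)oxy]pent-4-en-1-ol F1. Zn in AcOH cleaves the N–O bond to (2R)-4-methylpent-4-ene-1,2-diol F2. Et3SiCl and imidazole at −78 °C silylate the primary hydroxyl to give (2R)-4-methyl-1-[(triethylsilyl)oxy]pent-4-en-2-ol F3. DCC and DMAP esterify the secondary hydroxyl with acid 4 to give (2R)-4-methyl-1-[(triethylsilyl)oxy]pent-4-en-2-yl (2E)-4-[(tert-butyldimethylsilyl)oxy]-2-methylbut-2-enoate F4. PPTS in MeOH at 0 °C removes only the triethylsilyl group to give (2R)-1-hydroxy-4-methylpent-4-en-2-yl (2E)-4-[(tert-butyldimethylsilyl)oxy]-2-methylbut-2-enoate F5, which is oxidised at once with Dess–Martin periodinane to 7.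

Step 11 (ring-closing metathesis to a ten-membered ring with a trisubstituted olefin) may give oligomers or stall on the rigid lactone. The fallback closes the carbocycle first; it sets out from 17 and returns at 20. Hydroxy ester 17 is cyclised under the same catalyst at high dilution, where the open chain is more flexible, to ethyl 2-[(1S,2R,3E,7Z,10R)-10-{[(2E)-4-[(tert-butyldimethylsilyl)oxy]-2-methylbut-2-enoyl]oxy}-2-hydroxy-4,8-dimethylcyclodeca-3,7-dien-1-yl]prop-2-enoate F6. VO(acac)2 and t-BuOOH then epoxidise the allylic alcohol olefin syn to the hydroxyl to give ethyl (1(10)Z,4R,5R,6S,7S,8R)-8-{[(2E)-4-[(tert-butyldimethylsilyl)oxy]-2-methylbut-2-enoyl]oxy}-4,5-epoxy-6-hydroxygermacra-1(10),11(13)-dien-12-oate F7, which is lactonised with PPTS without isolation to 20.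

Step 9 (allylboration) may suffer from Lewis-acid-induced loss of the allylic ester or from weak facial control at C7.

**Further compounds**
F1 | step 4 | (2R)-4-methyl-2-[(phenylamino)oxy]pent-4-en-1-ol | OC[C@H](ONc1ccccc1)CC(C)=C
F2 | step 4 | (2R)-4-methylpent-4-ene-1,2-diol | OC[C@H](O)CC(C)=C
F3 | step 4 | (2R)-4-methyl-1-[(triethylsilyl)oxy]pent-4-en-2-ol | CC[Si](CC)(CC)OC[C@H](O)CC(C)=C
F4 | step 4 | (2R)-4-methyl-1-[(triethylsilyl)oxy]pent-4-en-2-yl (2E)-4-[(tert-butyldimethylsilyl)oxy]-2-methylbut-2-enoate | CC[Si](CC)(CC)OC[C@H](OC(=O)/C(C)=C/CO[Si](C)(C)C(C)(C)C)CC(C)=C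
F5 | step 4 | (2R)-1-hydroxy-4-methylpent-4-en-2-yl (2E)-4-[(tert-butyldimethylsilyl)oxy]-2-methylbut-2-enoate | OC[C@H](OC(=O)/C(C)=C/CO[Si](C)(C)C(C)(C)C)CC(C)=C
F6 | step 11 | ethyl 2-[(1S,2R,3E,7Z,10R)-10-{[(2E)-4-[(tert-butyldimethylsilyl)oxy]-2-methylbut-2-enoyl]oxy}-2-hydroxy-4,8-dimethylcyclodeca-3,7-dien-1-yl]prop-2-enoate | CCOC(=O)C(=C)[C@H]1[C@H](O)/C=C(\C)CC/C=C(C)\C[C@H]1OC(=O)/C(C)=C/CO[Si](C)(C)C(C)(C)C
F7 | step 11 | ethyl (1(10)Z,4R,5R,6S,7S,8R)-8-{[(2E)-4-[(tert-butyldimethylsilyl)oxy]-2-methylbut-2-enoyl]oxy}-4,5-epoxy-6-hydroxygermacra-1(10),11(13)-dien-12-oate | CCOC(=O)C(=C)[C@H]1[C@H](O)[C@H]2O[C@]2(C)CC/C=C(C)\C[C@H]1OC(=O)/C(C)=C/CO[Si](C)(C)C(C)(C)C
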